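**Remark on the chemistry (numbering and reading of the structure).** Labdane-type numbers are used: C1–C10 for the decalin (C4 gem-dimethyl, C5 ring-fusion CH, C8=C9 alkene, C10 quaternary), C11–C16 for the chain (C13 carries CH2OH, C16 is the carbinol), C17 for the lactone methine. Read this way the target is (5R,10S,16R,17S), cis-fused (H-5 and the C10 methyl on the same face), with a 13Z alkene (CH2OH cis to C15). "Dec" stands for the (4aR,8aS)-2,5,5,8a-tetramethyl-3,4,4a,5,6,7,8,8a-octahydronaphthalen-1-yl group, i.e. this cis-fused bicycle attached through C9. Precursor 26 differs from target 27 only by the ring oxygen; all other atoms and descriptors coincide, so neither structure needed correction.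

## Structural features

The target is a C25 hydroxy lactone built from two stereochemically isolated halves. The first is a cis-fused 4,4,10-trimethyloctalin: the ring-fusion carbons C5 (tertiary) and C10 (quaternary) are adjacent, C4 next to C5 is gem-dimethylated, and the tetrasubstituted C8=C9 alkene carries the C8 methyl and the side chain. The chain runs from C9 through C11–C12 to a trisubstituted Z alkene C13=C14 whose C13 bears a primary allylic CH2OH cis to C15, then through C15 to the secondary carbinol C16, which is bonded directly to C17, the β-carbon of a γ-butyrolactone. C16 and C17 are contiguous, but seven bonds separate C16 from C10, so the two pairs of stereocentres cannot relay information and each must be set on its own. Fragile points are the lactone (hydride, organometallics and above all base, under which the C16 oxygen can transacylate to an isomeric five-membered lactone), the allylic alcohol (ionisation in strong acid) and the electron-rich tetrasubstituted alkene (peracids, strong acid). The real difficulty is C17: it is stereogenic only because one of its CH2 arms ends in O and the other in C=O, and it has to be set beside C16 without a cyclic template. The cis fusion with a quaternary C10 and the Z geometry at C13=C14 are secondary problems. The key step exploits that the five lactone ring atoms (C17, its two CH2 groups, C=O and O) are a 3-substituted cyclobutanone plus one oxygen: in the four-membered ketone C17 lies on a local mirror plane, and inserting O into one of the two C(=O)–CH2 bonds creates the lactone and C17 in one event.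

## Logic of the disconnections

27 ⇒ 26. The ring O–CH2 bond of the lactone is cut and the oxygen removed, contracting the five-membered ring to the four-membered ketone of 26. C17 then stops being a stereocentre, and the base- and hydride-sensitive lactone is replaced by a ketone that can be masked. The gain is one stereocentre and one heteroatom fewer, and a ring that comes ready-made from 1. The forward step must put oxygen into one specific methylene–carbonyl bond under catalyst control and leave two alkenes and an allylic alcohol alone. 26 is used with both hydroxyls free, so that nothing has to be removed from the base-sensitive hydroxy lactone.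

26 ⇒ 24 (through 25). Only heteroatom bonds are cut: two Si–O bonds and two C–OCH3 bonds. The ketal of 24 lets the ketone pass hydride and coupling steps, and silicon ties O16 to the C13 oxymethyl group in an eight-membered ring. The forward step needs fluoride, then acid mild enough not to ionise the allylic alcohol.

24 ⇒ 23. The C13=C14 double bond is cut. In the eight-membered ring of 24 the alkene can only be cis within the ring, which puts the oxymethyl carbon and C15 on the same side; the Z geometry follows from ring size and not from a selective olefination. The gain is an open chain with two terminal alkenes. The forward step is a ring-closing metathesis onto a 1,1-disubstituted alkene at high dilution, with the C8=C9 alkene as a spectator.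

23 ⇒ 5 + 21. The two Si–O bonds are cut, dividing the molecule into a C10 and a C19 alcohol. The forward step is an unsymmetrical silylation: the hindered secondary alcohol 5 first with excess dichlorosilane (via 22), the primary alcohol 21 second.

5 ⇒ 3 (through 4). The C15–C16 bond is cut; C16 becomes the carbonyl carbon of 4, which has no stereocentre because the ring is symmetric. C16 is therefore set by catalyst control alone. The forward step must add allyl to the Re face of an α-branched aldehyde; working from the alcohol oxidation level avoids isolating 4.

3 ⇒ 2 ⇒ 1. Functional group changes only (alcohol from ester; ester and ketal from acid and ketone). The ketal must survive the hydride reduction.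

21 ⇒ 18 + 19 (through 20). The C12–C13 sp3–sp2 bond is cut. The three-carbon unit C13/CH2OH/=CH2 comes intact from 19, and the decalin carries only a vinyl group. The forward step needs hydroboration at the terminal alkene of 18 only, and an alkyl–alkenyl coupling that tolerates a free hydroxyl.

18 ⇒ 17 ⇒ 15 (through 16). The C9–C11 bond is cut, then the C9–O bond of the enol sulfonate, leading back to a C9 ketone. The ketone of 15 has a single α-hydrogen (at C8; C10 is quaternary), so enolisation fixes the tetrasubstituted C8=C9 alkene regiochemically. The forward step is a coupling at a vinyl sulfonate flanked by a quaternary carbon.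

15 ⇒ 14. Two C=C bonds are put back (C2=C3 and C7=C8); both are left over from ring construction and one hydrogenation removes them. The C8 configuration formed is irrelevant because C8 becomes sp2 again in 17.

14 ⇒ 13. The C3–C4 bond of ring A is cut, and one C4 methyl reverts to the =CH2 of an isopropenyl group. Quaternary C4 is thus made from the isopropenyl group of the chiral pool, and the ring closes between two substituents that are already cis, so the cis fusion is inherited. The forward step needs 6-exo insertion of an alkenylpalladium into a 1,1-disubstituted alkene to outrun its reduction, followed by hydride capture.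

13 ⇒ 11 ⇒ 9 + 8 (through 12 and 10). The C10–CH3 bond and then the C10–C1 bond are cut, both α to the C9 carbonyl. The order matters: the second electrophile enters anti to the C5 substituent, so methyl must come last to end up trans to the isopropenyl group. C5 of 9 supplies the absolute configuration of the decalin. The forward steps are two kinetic α′-enolisations of the cross-conjugated enone without elimination of the vinyl iodide.

8 ⇒ 7 ⇒ 6. Functional group changes (bromide from alcohol, alcohol from ester); the Z geometry needed for the six-membered ring closure is bought with 6.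

## Other disconnections considered

Alternative 1: The cut is the C16–C17 bond, made together with one C–O bond of an oxetane. Forward, aldehyde A2 is irradiated in furan A1. The excited carbonyl adds across one furan double bond through a 1,4-biradical, oxygen to the α-carbon and carbon to the β-carbon, and the exo adduct A3 should result.
- In its favour: A3 holds C16 and C17 with their relative configuration fixed by the exo mode, and its dihydrofuran ring contains all five lactone ring atoms with the oxygen in place. On relative control at C16/C17 this is better than the chosen plan, which sets the two centres in two unrelated catalytic steps.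
- Against it here: the adduct is racemic, so a resolution or another absolute-control element is needed. The acetal carbon must be reduced to CH2 by cleaving the oxetane C–O bond and the enol ether carbon oxidised to the lactone carbonyl, while acid opens such adducts easily with aromatisation to a 3-furylcarbinol and loss of C17. The four-carbon aldehyde ends at C13 in the alcohol oxidation state, so the Z-trisubstituted alkene and the union with the decalin still need their own solution.
- Comparison: both plans build this region from small achiral compounds (equal). The alternative uses excited-state, substrate-controlled diastereoselection; the chosen plan uses ground-state, catalyst-controlled group selection. In step count the alternative is expected to be longer (resolution, two redox adjustments, separate alkene construction), whereas the chosen plan needs seven steps from 1 to 27 on this side.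

Alternative 2: The cut is the C3–C4 bond of ring A, with ring B taken from 9. Forward, SnCl4 ionises tertiary chloride A4 at C4, the Z-vinylsilane attacks through its silicon-bearing carbon, and loss of Me3Si leaves the C2=C3 alkene of A5, which is the same compound as 14.
- In its favour: the β-silyl effect fixes both the site of attack and the alkene position, C4 is formed without a transition metal, and since A5 equals 14 the sequence could replace steps 6–8 without touching the rest.
- Against it here: the chloride requires HCl addition to the isopropenyl group in the presence of an acid-sensitive vinylsilane and an enone, the cation can lose a proton instead of cyclising, and one more operation is needed than in the chosen closure, which forms the same bond directly from 13.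
- Comparison: the structural idea is the same (ring A closed onto the isopropenyl carbon of a dialkylated 9, cis fusion inherited from the alkylation order), so the two are equal there. The mechanisms differ (carbocation with ipso-substitution against carbopalladation with hydride capture), and the alternative is better in that no organopalladium intermediate can be reduced prematurely. It is one step longer; reagent preparation is about equal. It does not touch the C17 problem and is kept as the fallback for step 8.

Alternative 3: The cuts are C5–C10 and C6–C7, opening both rings to triene imide A6. Forward, Me2AlCl chelates the imide carbonyls and the diene C7=C8–C9=C10 adds to the activated C5=C6 bond of the same chain. Because the tether is cis to the diene at C10, only the cis-fused transition state is within reach, and the auxiliary selects the face, giving A7.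
- In its favour: two rings, two C–C bonds and both ring-fusion stereocentres arise in one step, the C8=C9 alkene appears in the right place with C11 already oxygenated, and no terpene from the chiral pool is needed. In complexity gained per step this is better than the chosen plan, which uses steps 6–10 for the same result.
- Against it here: the diene terminus C10 is fully substituted and the dienophile carbon C5 is neopentyl, so two very crowded carbons must be joined. The tetrasubstituted diene must be geometrically pure and may isomerise under the Lewis acid. The acyl group on C6 is not in the target and must be cleaved and excised, about three further steps.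
- Comparison: the source of absolute configuration is stoichiometric in both (auxiliary against chiral pool; equal). The mechanism is a concerted pericyclic closure against stepwise enolate alkylation and organopalladium cyclisation. The count to a compound such as 21 is expected to be higher for the alternative, because A6 itself needs a long linear assembly.

Key step: step 16

## Steps

Step 1
Reactants: 1 3-oxocyclobutane-1-carboxylic acid
Product: 2 methyl 3,3-dimethoxycyclobutane-1-carboxylate
Conditions: HC(OMe)3, MeOH, TsOH·H2O (cat.), reflux
Reagents that add atoms: methanol, CO; trimethyl orthoformate, COC(OC)OC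
Why: Fischer esterification and ketalisation run under the same acid catalysis and the orthoformate consumes the water, so both should go to completion; the dimethyl ketal shields the strained ketone from hydride and from the later coupling steps.

Step 2
Reactants: 2 methyl 3,3-dimethoxycyclobutane-1-carboxylate
Product: 3 (3,3-dimethoxycyclobutyl)methanol
Conditions: LiAlH4, THF, 0 °C → rt
Reagents that add atoms: none
Why: Hydride reduction of an ester to the primary alcohol; the ketal is inert to LiAlH4 and the basic work-up.

Step 3
Reactants: 3 (3,3-dimethoxycyclobutyl)methanol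
Product: 5 (R)-1-(3,3-dimethoxycyclobutyl)but-3-en-1-ol, via 3,3-dimethoxycyclobutane-1-carbaldehyde 4 (not isolated)
Conditions: [Ir(cod)Cl]2 (2.5 mol%), (R)-Cl,MeO-BIPHEP (5 mol%), 4-chloro-3-nitrobenzoic acid (10 mol%), Cs2CO3 (20 mol%), allyl acetate, THF, 100 °C (sealed)
Reagents that add atoms: allyl acetate, C=CCOC(C)=O
Why: Iridium-catalysed transfer-hydrogenative carbonyl allylation (Krische allylation): the alcohol is dehydrogenated to aldehyde 4, which is allylated by the chiral π-allyliridium benzoate complex through a closed chair transition state, so C16 is set by the ligand. The (R)-ligand is expected, by the usual correlation for this catalyst family, to deliver allyl to the Re face and give (R)-5; the sense should be checked (Mosher esters), the antipodal ligand being equally available. The ketal tolerates the buffered medium.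

Step 4
Reactants: 6 ethyl (Z)-3-iodoprop-2-enoate
Product: 7 (Z)-3-iodoprop-2-en-1-ol
Conditions: iBu2AlH (2.2 equiv), CH2Cl2, −78 → −40 °C
Reagents that add atoms: none
Why: 1,2-Reduction of the enoate to the allylic alcohol by the aluminium hydride; at low temperature the Z vinyl iodide should be neither reduced nor isomerised.

Step 5
Reactants: 7 (Z)-3-iodoprop-2-en-1-ol
Product: 8 (Z)-3-bromo-1-iodoprop-1-ene
Conditions: CBr4, PPh3, CH2Cl2, 0 °C
Reagents that add atoms: carbon tetrabromide, BrC(Br)(Br)Br
Why: Appel bromination under neutral conditions; SN2 displacement at the primary allylic carbon leaves the alkene position and Z geometry untouched.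

Step 6
Reactants: 9 (S)-carvone; 8 (Z)-3-bromo-1-iodoprop-1-ene
Product: 11 (5S)-6-[(Z)-3-iodoprop-2-en-1-yl]-2-methyl-5-(prop-1-en-2-yl)cyclohex-2-en-1-one (C6 epimers; 5,6-trans major), via lithium dienolate of carvone 10 (not isolated)
Conditions: LiN(iPr)2 (1.05 equiv), THF, −78 °C; then 8, −78 → −20 °C
Reagents that add atoms: none
Why: Kinetic α′-deprotonation of the cross-conjugated enone at C6 and C-alkylation by the reactive allylic bromide (enolate alkylation). The C6 configuration is immaterial because this carbon is enolised again in step 7.

Step 7
Reactants: 11 (5S)-6-[(Z)-3-iodoprop-2-en-1-yl]-2-methyl-5-(prop-1-en-2-yl)cyclohex-2-en-1-one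
Product: 13 (5R,6S)-6-[(Z)-3-iodoprop-2-en-1-yl]-2,6-dimethyl-5-(prop-1-en-2-yl)cyclohex-2-en-1-one (6-methyl trans to isopropenyl), via lithium enolate of the monoalkylated enone 12 (not isolated)
Conditions: LiN(iPr)2 (1.1 equiv), THF, −78 °C; then MeI, DMPU, −78 → −20 °C
Reagents that add atoms: iodomethane, CI
Why: Second α′-alkylation: the tetrasubstituted enolate should take up methyl on the face opposite the neighbouring C5 isopropenyl group, which sets quaternary C10 with the iodoallyl arm cis to isopropenyl and so fixes the later cis ring fusion. Low temperature and near-stoichiometric base should prevent dehydroiodination of the vinyl iodide.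

Step 8
Reactants: 13 (5R,6S)-6-[(Z)-3-iodoprop-2-en-1-yl]-2,6-dimethyl-5-(prop-1-en-2-yl)cyclohex-2-en-1-one
Product: 14 (4aR,8aS)-2,5,5,8a-tetramethyl-4a,5,8,8a-tetrahydronaphthalen-1(4H)-one (cis-fused)
Conditions: Pd(OAc)2 (10 mol%), PPh3 (20 mol%), HCO2Na (1.5 equiv), Et4NCl, DMF, 80 °C
Reagents that add atoms: none
Why: Intramolecular reductive Heck reaction (cyclisation with hydride capture): zerovalent palladium inserts into the vinyl C–I bond, 6-exo-trig syn-carbopalladation of the internal isopropenyl carbon forms C3–C4 and quaternary C4, and the resulting neopentyl-type alkylpalladium, which has no β-hydrogen, is reduced by formate to the second C4 methyl. No stereocentre is created; the fusion is cis because the two reacting arms are already cis on ring B.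

Step 9
Reactants: 14 (4aR,8aS)-2,5,5,8a-tetramethyl-4a,5,8,8a-tetrahydronaphthalen-1(4H)-one
Product: 15 (4aR,8aS)-2,5,5,8a-tetramethyloctahydronaphthalen-1(2H)-one (cis-fused; C2 epimers)
Conditions: H2 (1 atm), Pd/C (10 wt%), EtOAc, rt
Reagents that add atoms: none
Why: Heterogeneous hydrogenation saturates the cis-disubstituted ring A alkene and the enone C=C and leaves the hindered ketone; the configuration formed at C8 does not matter because C8 becomes sp2 again in step 10.

Step 10
Reactants: 15 (4aR,8aS)-2,5,5,8a-tetramethyloctahydronaphthalen-1(2H)-one
Product: 17 (4aR,8aS)-2,5,5,8a-tetramethyl-3,4,4a,5,6,7,8,8a-octahydronaphthalen-1-yl trifluoromethanesulfonate, via potassium enolate of the decalone 16 (not isolated)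
Conditions: KN(SiMe3)2, THF, −78 → 0 °C; then PhNTf2, 0 °C → rt
Reagents that add atoms: N-phenylbis(trifluoromethanesulfonimide), O=S(=O)(N(c1ccccc1)S(=O)(=O)C(F)(F)F)C(F)(F)F
Why: The ketone has only one α-hydrogen (C8; C10 is quaternary), so enolisation can give only the C8=C9 enolate, and O-sulfonylation fixes the tetrasubstituted alkene (enol triflate formation, as for 2,2,6-trimethylcyclohexanone).

Step 11
Reactants: 17 (4aR,8aS)-2,5,5,8a-tetramethyl-3,4,4a,5,6,7,8,8a-octahydronaphthalen-1-yl trifluoromethanesulfonate
Product: 18 (4aR,8aS)-1-ethenyl-2,5,5,8a-tetramethyl-3,4,4a,5,6,7,8,8a-octahydronaphthalene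
Conditions: CH2=CHSnBu3 (1.5 equiv), Pd(PPh3)4 (5 mol%), LiCl (3 equiv), THF, reflux
Reagents that add atoms: tributyl(vinyl)stannane, C=C[Sn](CCCC)(CCCC)CCCC
Why: Stille coupling of a hindered enol triflate; chloride replaces triflate on palladium and speeds transmetallation, and the same coupling is established for 2,6,6-trimethylcyclohexenyl triflates, which have the same substitution pattern around the reacting carbon.

Step 12
Reactants: 18 (4aR,8aS)-1-ethenyl-2,5,5,8a-tetramethyl-3,4,4a,5,6,7,8,8a-octahydronaphthalene; 19 2-bromoprop-2-en-1-ol
Product: 21 4-Dec-2-methylidenebutan-1-ol, via B-alkyl-9-borabicyclononane 20 (not isolated)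
Conditions: 9-BBN (1.3 equiv), THF, 0 °C → rt; then H2O, 19, Pd(dppf)Cl2 (5 mol%), AsPh3, Cs2CO3, DMF, rt → 50 °C
Reagents that add atoms: none
Why: 9-BBN should hydroborate only the monosubstituted terminal alkene (boron at C12) and leave the tetrasubstituted one; the alkylborane then undergoes B-alkyl Suzuki–Miyaura coupling with the vinyl bromide, the dppf ligand suppressing β-hydride elimination and the aqueous carbonate medium tolerating the free hydroxyl.

Step 13
Reactants: 5 (R)-1-(3,3-dimethoxycyclobutyl)but-3-en-1-ol; 21 4-Dec-2-methylidenebutan-1-ol
Product: 23 {[(R)-1-(3,3-dimethoxycyclobutyl)but-3-en-1-yl]oxy}(4-Dec-2-methylidenebutoxy)diisopropylsilane, via chlorosilyl ether 22 (not isolated)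
Conditions: 5, iPr2SiCl2 (2 equiv), imidazole, CH2Cl2, 0 °C; volatiles removed in vacuo; then 21, imidazole, CH2Cl2, rt
Reagents that add atoms: dichlorodiisopropylsilane, CC(C)[Si](Cl)(Cl)C(C)C
Why: Stepwise O-silylation: the hindered secondary alcohol with excess dichlorosilane should stop at the monochloride because a second substitution at the crowded silicon is slow, and the chloride then silylates the primary allylic alcohol (temporary silicon tether); no stereocentre is touched.

Step 14
Reactants: 23 {[(R)-1-(3,3-dimethoxycyclobutyl)but-3-en-1-yl]oxy}(4-Dec-2-methylidenebutoxy)diisopropylsilane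
Product: 24 (4R)-4-(3,3-dimethoxycyclobutyl)-7-(2-Dec-ethyl)-2,2-diisopropyl-1,3-dioxa-2-silacyclooct-6-ene (ring alkene cis)
Conditions: RuCl2(=CHPh)(H2IMes)(PCy3) (second-generation Grubbs catalyst, 10 mol%), CH2Cl2 (0.005 M), reflux
Reagents that add atoms: none
Why: Silicon-tethered ring-closing metathesis: the ruthenium carbene loads at the monosubstituted alkene and closes onto the 1,1-disubstituted one with loss of ethylene. The eight-membered ring can hold only a cis ring alkene, which is the required 13Z geometry (CH2O cis to C15); the tetrasubstituted C8=C9 alkene is inert to metathesis.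

Step 15
Reactants: 24 (4R)-4-(3,3-dimethoxycyclobutyl)-7-(2-Dec-ethyl)-2,2-diisopropyl-1,3-dioxa-2-silacyclooct-6-ene
Product: 26 3-[(1R,3Z)-6-Dec-1-hydroxy-4-(hydroxymethyl)hex-3-en-1-yl]cyclobutan-1-one, via ketal diol 25 (not isolated)
Conditions: Bu4NF (2.5 equiv), THF, 0 °C → rt; then 1 M aq. HCl to pH 1, rt
Reagents that add atoms: water, O
Why: Fluoride cleaves both Si–O bonds (desilylation), and dilute aqueous acid then hydrolyses the dimethyl ketal through the oxocarbenium ion; primary allylic and secondary homoallylic alcohols should not ionise under these conditions, so C16 and the alkene geometry are preserved.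

Step 16
Reactants: 26 3-[(1R,3Z)-6-Dec-1-hydroxy-4-(hydroxymethyl)hex-3-en-1-yl]cyclobutan-1-one
Product: 27 (4S)-4-[(1R,3Z)-6-Dec-1-hydroxy-4-(hydroxymethyl)hex-3-en-1-yl]oxolan-2-one (CNP0164639.3)
Conditions: 30% aq. H2O2 (1.5 equiv), (R)-3,3′-di(pyren-1-yl)-5,5′,6,6′,7,7′,8,8′-octahydro-1,1′-binaphthalene-2,2′-diyl hydrogen phosphate (10 mol%), CHCl3, −40 °C; Na2SO3 quench
Reagents that add atoms: hydrogen peroxide, OO
Why: The phosphoric acid binds the ketone through P–OH and H2O2 through P=O, peroxide adds to the strained carbonyl to give the Criegee hemiperketal, and the ring CH2 antiperiplanar to the O–O bond shifts from carbon to oxygen with retention as water leaves. The closest known reaction type is the chiral phosphoric acid-catalysed asymmetric Baeyer–Villiger oxidation of prochiral 3-substituted cyclobutanones with aqueous H2O2. The five-membered lactone is closed by ring expansion of the four-membered ring (1,2-shift of carbon to oxygen), not by cyclisation of an open chain, so no exo/endo question arises and no base is needed. C17 becomes stereogenic here, and its configuration is decided by which of the two diastereotopic CH2 groups migrates; the chiral pocket of the acid controls this, with the adjacent C16 carbinol as a weaker second influence, and the acid antipode is chosen for the matched pairing (the (R)-acid is expected to give the sense needed for 17S by analogy with simple 3-substituted cyclobutanones, to be confirmed on a model ketone). The step needs chemoselectivity for the ketone over two alkenes and an allylic alcohol, which ring strain secures, since H2O2 without a metal or peracid should not epoxidise isolated alkenes at −40 °C. There is no regiochemical question because both α-carbons are CH2. The low temperature holds back the uncatalysed background oxidation, and the weakly acidic, base-free medium with a neutral reductive quench keeps the C16 hydroxyl from attacking the new lactone.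

## Compound list

1 | 3-oxocyclobutane-1-carboxylic acid | O=C1CC(C1)C(=O)O | starting material
2 | methyl 3,3-dimethoxycyclobutane-1-carboxylate | COC(=O)C1CC(OC)(OC)C1 | intermediate
3 | (3,3-dimethoxycyclobutyl)methanol | OCC1CC(OC)(OC)C1 | intermediate
4 | 3,3-dimethoxycyclobutane-1-carbaldehyde (formed in situ) | O=CC1CC(OC)(OC)C1 | intermediate
5 | (R)-1-(3,3-dimethoxycyclobutyl)but-3-en-1-ol | C=CC[C@@H](O)C1CC(OC)(OC)C1 | intermediate
6 | ethyl (Z)-3-iodoprop-2-enoate | CCOC(=O)/C=C\I | starting material
7 | (Z)-3-iodoprop-2-en-1-ol | OC/C=C\I | intermediate
8 | (Z)-3-bromo-1-iodoprop-1-ene | BrC/C=C\I | intermediate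
9 | (S)-carvone, (5S)-2-methyl-5-(prop-1-en-2-yl)cyclohex-2-en-1-one | CC1=CC[C@@H](CC1=O)C(C)=C | starting material
10 | lithium dienolate of 9, C6=C1–OLi (formed in situ) | CC1=CC[C@@H](C=C1O[Li])C(C)=C | intermediate
11 | (5S)-6-[(Z)-3-iodoprop-2-en-1-yl]-2-methyl-5-(prop-1-en-2-yl)cyclohex-2-en-1-one (C6 epimers, 5,6-trans major) | CC1=CC[C@@H](C(C/C=C\I)C1=O)C(C)=C | intermediate
12 | lithium enolate of 11, C6=C1–OLi (formed in situ) | CC1=CC[C@@H](C(C/C=C\I)=C1O[Li])C(C)=C | intermediate
13 | (5R,6S)-6-[(Z)-3-iodoprop-2-en-1-yl]-2,6-dimethyl-5-(prop-1-en-2-yl)cyclohex-2-en-1-one (6-methyl trans to isopropenyl) | CC1=CC[C@@H]([C@](C)(C/C=C\I)C1=O)C(C)=C | intermediate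
14 | (4aR,8aS)-2,5,5,8a-tetramethyl-4a,5,8,8a-tetrahydronaphthalen-1(4H)-one (cis-fused) | CC1=CC[C@@H]2C(C)(C)C=CC[C@]2(C)C1=O | intermediate
15 | (4aR,8aS)-2,5,5,8a-tetramethyloctahydronaphthalen-1(2H)-one (cis-fused, C2 epimers) | CC1CC[C@@H]2C(C)(C)CCC[C@]2(C)C1=O | intermediate
16 | potassium enolate of 15, C8=C9–OK (formed in situ) | CC1=C(O[K])[C@@]2(C)CCCC(C)(C)[C@H]2CC1 | intermediate
17 | Dec trifluoromethanesulfonate | CC1=C(OS(=O)(=O)C(F)(F)F)[C@@]2(C)CCCC(C)(C)[C@H]2CC1 | intermediate
18 | (4aR,8aS)-1-ethenyl-2,5,5,8a-tetramethyl-3,4,4a,5,6,7,8,8a-octahydronaphthalene | CC1=C(C=C)[C@@]2(C)CCCC(C)(C)[C@H]2CC1 | intermediate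
19 | 2-bromoprop-2-en-1-ol | OCC(Br)=C | starting material
20 | 9-(2-Dec-ethyl)-9-borabicyclo[3.3.1]nonane (formed in situ) | CC1=C(CCB3C4CCCC3CCC4)[C@@]2(C)CCCC(C)(C)[C@H]2CC1 | intermediate
21 | 4-Dec-2-methylidenebutan-1-ol | CC1=C(CCC(=C)CO)[C@@]2(C)CCCC(C)(C)[C@H]2CC1 | intermediate
22 | chloro{[(R)-1-(3,3-dimethoxycyclobutyl)but-3-en-1-yl]oxy}diisopropylsilane (formed in situ) | C=CC[C@@H](O[Si](Cl)(C(C)C)C(C)C)C1CC(OC)(OC)C1 | intermediate
23 | {[(R)-1-(3,3-dimethoxycyclobutyl)but-3-en-1-yl]oxy}(4-Dec-2-methylidenebutoxy)diisopropylsilane | CC1=C(CCC(=C)CO[Si](C(C)C)(C(C)C)O[C@H](CC=C)C3CC(OC)(OC)C3)[C@@]2(C)CCCC(C)(C)[C@H]2CC1 | intermediate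
24 | (4R)-4-(3,3-dimethoxycyclobutyl)-7-(2-Dec-ethyl)-2,2-diisopropyl-1,3-dioxa-2-silacyclooct-6-ene (ring alkene cis) | CC1=C(CC/C3=C/C[C@@H](O[Si](C(C)C)(C(C)C)OC3)C4CC(OC)(OC)C4)[C@@]2(C)CCCC(C)(C)[C@H]2CC1 | intermediate
25 | (2Z,5R)-2-(2-Dec-ethyl)-5-(3,3-dimethoxycyclobutyl)pent-2-ene-1,5-diol (formed in situ) | CC1=C(CC/C(=C/C[C@@H](O)C3CC(OC)(OC)C3)CO)[C@@]2(C)CCCC(C)(C)[C@H]2CC1 | intermediate
26 | 3-[(1R,3Z)-6-Dec-1-hydroxy-4-(hydroxymethyl)hex-3-en-1-yl]cyclobutan-1-one | CC1=C(CC/C(=C/C[C@@H](O)C3CC(=O)C3)CO)[C@@]2(C)CCCC(C)(C)[C@H]2CC1 | intermediate
27 | (4S)-4-[(1R,3Z)-6-Dec-1-hydroxy-4-(hydroxymethyl)hex-3-en-1-yl]oxolan-2-one, CNP0164639.3 | CC1=C(CC/C(=C/C[C@@H](O)[C@@H]2COC(=O)C2)CO)[C@@]2(C)CCCC(C)(C)[C@H]2CC1 | target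

## Step count and least certain steps

Total step count: 16. Longest linear sequence: 13 steps (6 → 7 → 8 in steps 4–5, then steps 6–16 to 27). From 9 alone it is 11 steps; the branch from 1 contributes 3 steps before the union in step 13.

Step 16 (key step). Most likely failure: weak differentiation between the two ring methylenes. The acid's pocket is known to work on simple 3-substituted ketones, whereas here the substituent is a branched hydroxyalkyl group whose own stereocentre and free hydroxyls may work against the catalyst; a slow uncatalysed oxidation would erode selectivity further. Fallback: move the oxygen insertion to the small fragment, where less chemoselective but stronger catalyst systems can be used and the unwanted epimer removed early. Setting out from 5, the ketal is hydrolysed (PPTS, acetone/H2O) to (R)-1-(3-oxocyclobutyl)but-3-en-1-ol F1. Asymmetric Baeyer–Villiger oxidation of F1 (the same acid with H2O2, a Baeyer–Villiger monooxygenase, or a chiral Sc(OTf)3–N,N′-dioxide complex with a peracid, the only alkene now being monosubstituted) gives (S)-4-[(R)-1-hydroxybut-3-en-1-yl]oxolan-2-one F2, which is freed from its C17 epimer by chromatography. F2 is tethered to 21 as in step 13 to give the lactone-bearing bis(alkoxy)silane F3, ring-closing metathesis as in step 14 gives the eight-membered lactone silaketal F4, and HF·pyridine in THF (acidic, so no transacylation) releases 27, where the route is rejoined.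

Step 8. Most likely failure: reduction of the alkenylpalladium intermediate by formate before the slow insertion into the 1,1-disubstituted alkene, or insertion at the enone instead. Fallback: cationic closure of the same bond. Setting out from 9, alkylation as in step 6 with (Z)-(3-bromoprop-1-en-1-yl)trimethylsilane F6 gives the monoalkylated enone F7. F6 is made from commercial 3-(trimethylsilyl)prop-2-yn-1-ol by cis-semihydrogenation over nickel boride from Ni(OAc)2 and NaBH4 with ethylenediamine to (Z)-3-(trimethylsilyl)prop-2-en-1-ol F5, followed by Appel bromination. Methylation as in step 7 gives the quaternary ketone F8, HCl (CH2Cl2, −78 °C) adds to the isopropenyl group to give tertiary chloride F9, and SnCl4 (CH2Cl2, −78 °C) ionises it. The vinylsilane then attacks through its silicon-bearing carbon with loss of Me3Si, and the route is rejoined at 14.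

Step 14. Most likely failure: slow closure of the eight-membered ring onto the 1,1-disubstituted alkene, so that intermolecular metathesis through the terminal alkene (oligomerisation) takes over. Fallback: replace the silicon tether by an ester so that a six-membered ring is closed. Setting out from 21, MnO2 (CH2Cl2) gives 4-Dec-2-methylidenebutanal F10, and NaClO2/NaH2PO4/2-methylbut-2-ene gives 4-Dec-2-methylidenebutanoic acid F11. Esterification with 5 (2,4,6-trichlorobenzoyl chloride, Et3N, DMAP) gives the acrylate ester F12. Ring-closing metathesis with the catalyst of step 14 gives the α-substituted 5,6-dihydropyran-2-one F13, in which the ring holds the carbonyl carbon cis to C15. Excess iBu2AlH (CH2Cl2, −78 → 0 °C) reduces F13 to the Z-diol 25, where the route is rejoined (acid hydrolysis as in the second stage of step 15).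

Step 3. Most likely failure: sluggish dehydrogenation or reduced facial selectivity with the α-branched aldehyde at 100 °C. Fallback: separate oxidation and allylation. Setting out from 3, Swern oxidation gives 4 as an isolated aldehyde, which is allylated at low temperature with allylboronic acid pinacol ester under a chiral BINOL-derived phosphoric acid (TRIP), or with the antipode of B-allyldiisopinocampheylborane that attacks the Re face; the route is rejoined at 5. No new compound is made.

## Further compounds

F1 | step 16 | (R)-1-(3-oxocyclobutyl)but-3-en-1-ol | C=CC[C@@H](O)C1CC(=O)C1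
F2 | step 16 | (S)-4-[(R)-1-hydroxybut-3-en-1-yl]oxolan-2-one | C=CC[C@@H](O)[C@@H]1COC(=O)C1
F3 | step 16 | (4-Dec-2-methylidenebutoxy){[(R)-1-((S)-5-oxooxolan-3-yl)but-3-en-1-yl]oxy}diisopropylsilane | CC1=C(CCC(=C)CO[Si](C(C)C)(C(C)C)O[C@H](CC=C)[C@@H]3COC(=O)C3)[C@@]2(C)CCCC(C)(C)[C@H]2CC1
F4 | step 16 | (4S)-4-[(4R)-7-(2-Dec-ethyl)-2,2-diisopropyl-1,3-dioxa-2-silacyclooct-6-en-4-yl]oxolan-2-one | CC1=C(CC/C3=C/C[C@@H](O[Si](C(C)C)(C(C)C)OC3)[C@@H]4COC(=O)C4)[C@@]2(C)CCCC(C)(C)[C@H]2CC1
F5 | step 8 | (Z)-3-(trimethylsilyl)prop-2-en-1-ol | OC/C=C\[Si](C)(C)C
F6 | step 8 | (Z)-(3-bromoprop-1-en-1-yl)trimethylsilane | BrC/C=C\[Si](C)(C)C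
F7 | step 8 | (5S)-2-methyl-5-(prop-1-en-2-yl)-6-[(Z)-3-(trimethylsilyl)prop-2-en-1-yl]cyclohex-2-en-1-one (C6 epimers) | CC1=CC[C@@H](C(C/C=C\[Si](C)(C)C)C1=O)C(C)=C
F8 | step 8 | (5R,6S)-2,6-dimethyl-5-(prop-1-en-2-yl)-6-[(Z)-3-(trimethylsilyl)prop-2-en-1-yl]cyclohex-2-en-1-one | CC1=CC[C@@H]([C@](C)(C/C=C\[Si](C)(C)C)C1=O)C(C)=C
F9 | step 8 | 5-(2-chloropropan-2-yl) analogue of F8 (tertiary chloride, ring configuration as in F8) | CC1=CC[C@@H]([C@](C)(C/C=C\[Si](C)(C)C)C1=O)C(C)(C)Cl
F10 | step 14 | 4-Dec-2-methylidenebutanal | CC1=C(CCC(=C)C=O)[C@@]2(C)CCCC(C)(C)[C@H]2CC1
F11 | step 14 | 4-Dec-2-methylidenebutanoic acid | CC1=C(CCC(=C)C(=O)O)[C@@]2(C)CCCC(C)(C)[C@H]2CC1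
F12 | step 14 | (R)-1-(3,3-dimethoxycyclobutyl)but-3-en-1-yl 4-Dec-2-methylidenebutanoate | CC1=C(CCC(=C)C(=O)O[C@H](CC=C)C3CC(OC)(OC)C3)[C@@]2(C)CCCC(C)(C)[C@H]2CC1
F13 | step 14 | (6R)-3-(2-Dec-ethyl)-6-(3,3-dimethoxycyclobutyl)-5,6-dihydro-2H-pyran-2-one | CC1=C(CCC3=CC[C@@H](OC3=O)C4CC(OC)(OC)C4)[C@@]2(C)CCCC(C)(C)[C@H]2CC1
F0 | step 3 | none | none
A1 | alternative 1 | furan | c1ccoc1
A2 | alternative 1 | 4-(tert-butyldimethylsilyloxy)butanal | CC(C)(C)[Si](C)(C)OCCCC=O
A3 | alternative 1 | exo-6-[3-(tert-butyldimethylsilyloxy)propyl]-2,7-dioxabicyclo[3.2.0]hept-3-ene (needed enantiomer) | CC(C)(C)[Si](C)(C)OCCC[C@H]1O[C@@H]2OC=C[C@H]12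
A4 | alternative 2 | tertiary chloride carrying the Z-vinylsilane (same structure as F9) | CC1=CC[C@@H]([C@](C)(C/C=C\[Si](C)(C)C)C1=O)C(C)(C)Cl
A5 | alternative 2 | cis-fused bicyclic dienone with C2=C3 alkene (identical with 14) | CC1=CC[C@@H]2C(C)(C)C=CC[C@]2(C)C1=O
A6 | alternative 3 | triene imide, tether cis to the diene at C10, E-enimide, (R)-4-benzyloxazolidinone auxiliary | C=C(C)/C(CO[Si](C)(C)C(C)(C)C)=C(C)\CCCC(C)(C)/C=C/C(=O)N1C(=O)OC[C@H]1Cc1ccccc1
A7 | alternative 3 | cis-fused octalin imide with the auxiliary acyl group on C6 | CC1=C(CO[Si](C)(C)C(C)(C)C)[C@@]2(C)CCCC(C)(C)[C@H]2[C@@H](C1)C(=O)N1C(=O)OC[C@H]1Cc1ccccc1
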